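**Retrosynthetic overview**
- The benzylic C–O bond is traced back to a formyl group: target 5 comes from 2,3,6-tribromo-4,5-dihydroxybenzaldehyde 4 by hydride reduction.
- The three C–Br bonds are disconnected together: 4 comes from 3,4-dihydroxybenzaldehyde 1 by exhaustive electrophilic bromination, since every free ring position is ortho or para to a phenolic OH.
- No ring is formed; the benzene ring is bought intact and no protecting group is used.

Assumption: the target has no stereocentre (it is achiral), so no stereocontrol is needed.

**Route**

Step 1
Reactants: 1 3,4-dihydroxybenzaldehyde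
Product: 4 2,3,6-tribromo-4,5-dihydroxybenzaldehyde, via 3-bromo-4,5-dihydroxybenzaldehyde 2 (not isolated), via 2,3-dibromo-4,5-dihydroxybenzaldehyde 3 (not isolated)
Conditions: Br2 (3.5 equiv), Fe powder (5 mol %), AcOH, 20 °C then 60 °C, 12 h; pour into ice-cold aqueous NaHSO3, filter
Reagents that add atoms: bromine, BrBr
Why: Threefold electrophilic aromatic substitution (bromination) fills the three free positions, each ortho or para to a free OH (first ortho to the 4-OH, then para and finally ortho to the 3-OH), while the HBr formed and the bisulfite work-up keep the catechol reduced; no stereocentre is formed.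

Step 2
Reactants: 4 2,3,6-tribromo-4,5-dihydroxybenzaldehyde
Product: 5 (2,3,6-tribromo-4,5-dihydroxyphenyl)methanol
Conditions: NaBH4 (2.5 equiv), THF/H2O 4:1, N2, 0 °C, 1 h; then cold 1 M HCl to pH 4–5, EtOAc extraction
Reagents that add atoms: none
Why: Borohydride reduction of the aldehyde (nucleophilic hydride addition) gives the primary benzylic alcohol; aryl bromides and phenols are inert to NaBH4 at 0 °C, and the alcohol-free solvent with a cold, weakly acidic work-up avoids ether formation at the p-hydroxybenzylic carbon; no stereocentre is formed.

**Compound list**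
1 | 3,4-dihydroxybenzaldehyde (protocatechualdehyde) | O=Cc1ccc(O)c(O)c1 | starting material
2 | 3-bromo-4,5-dihydroxybenzaldehyde | O=Cc1cc(O)c(O)c(Br)c1 | intermediate
3 | 2,3-dibromo-4,5-dihydroxybenzaldehyde | O=Cc1cc(O)c(O)c(Br)c1Br | intermediate
4 | 2,3,6-tribromo-4,5-dihydroxybenzaldehyde | O=Cc1c(Br)c(O)c(O)c(Br)c1Br | intermediate
5 | (2,3,6-tribromo-4,5-dihydroxyphenyl)methanol | OCc1c(Br)c(O)c(O)c(Br)c1Br | target

**Totals**
Total step count: 2
Longest linear sequence: 2

**Steps most likely to fail**
The route has only two steps, so both are ranked and no third can be named.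

Most likely to fail: step 1. The risks are bromodeformylation at the carbon para to the 4-OH (giving tetrabromocatechol), oxidation of the free catechol to quinone-derived tar, and a stalled third bromination. The fallback masks the phenol para to the formyl group. It sets out from compound 2, isolated by stopping the bromination of 1 after 1.0 equiv of Br2 in AcOH at 20 °C without Fe powder. Selective O-methylation of the more acidic 4-OH (iodomethane MeI 1.05 equiv, Li2CO3, DMF, 40 °C) gives 3-bromo-5-hydroxy-4-methoxybenzaldehyde F1. Dibromination ortho and para to the one remaining free OH, which is meta to the formyl group and so cannot trigger ipso attack (Br2 2.3 equiv, Fe powder 5 mol %, AcOH, 20 to 50 °C), gives 2,3,6-tribromo-5-hydroxy-4-methoxybenzaldehyde F2. Ether cleavage with BBr3 (CH2Cl2, −78 to 20 °C, then water) brings the fallback back to the route at compound 4.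

Second most likely to fail: step 2. The risks are sluggish reduction of the phenoxide or borate-chelated aldehyde, over-reduction to the methyl arene through a quinone methide, and loss of the p-hydroxybenzylic alcohol on work-up. The fallback carries the catechol through the reduction in protected form. It sets out from compound 4. Acetylation (Ac2O, pyridine, DMAP 5 mol %, CH2Cl2, 0 to 20 °C) gives 3,4,6-tribromo-5-formyl-1,2-phenylene diacetate F3. Neutral reduction with BH3·THF (THF, 0 °C), which leaves aryl acetates alone, gives 3,4,6-tribromo-5-(hydroxymethyl)-1,2-phenylene diacetate F4. Hydrolysis with LiOH (THF/H2O, N2, 0 °C, then pH 4–5) brings the fallback back to the route at compound 5.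

**Further compounds**
F1 | step 1 | 3-bromo-5-hydroxy-4-methoxybenzaldehyde | O=Cc1cc(O)c(OC)c(Br)c1
F2 | step 1 | 2,3,6-tribromo-5-hydroxy-4-methoxybenzaldehyde | O=Cc1c(Br)c(O)c(OC)c(Br)c1Br
F3 | step 2 | 3,4,6-tribromo-5-formyl-1,2-phenylene diacetate | CC(=O)Oc1c(OC(C)=O)c(Br)c(C=O)c(Br)c1Br
F4 | step 2 | 3,4,6-tribromo-5-(hydroxymethyl)-1,2-phenylene diacetate | CC(=O)Oc1c(OC(C)=O)c(Br)c(CO)c(Br)c1Br
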